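## Retrosynthetic overview

1. Target ⇐ global hydrogenolysis of the heptabenzyl ether of the (2R,3R)-flavan-3-ol 7-gallate.
2. C2 and C3 ⇐ set together from the racemic flavan-3-one by asymmetric transfer hydrogenation under dynamic kinetic resolution (C2–H is labile next to the ketone).
3. Key disconnection C3–C4 (with O1–C2): the nitronate formed from the B-ring nitrostyrene acts as a masked acyl anion at C3 and adds to the A-ring aldehyde carbon (C4); a reductive Nef reaction in the same flask reveals the C3 ketone.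
4. A-ring aldehyde ⇐ Vilsmeier formylation of 5-benzyloxyresorcinol, then gallate on the one non-chelated OH (this fixes the 5-O/7-O pattern); nitrostyrene ⇐ tribenzyloxybenzaldehyde + nitromethane.
5. Ring order: rings A and B are bought as arenes; the pyran ring C is the only ring formed (step 4).

Assumption: 5-(benzyloxy)benzene-1,3-diol, 3,4,5-tris(benzyloxy)benzoic acid and 3,4,5-tris(benzyloxy)benzaldehyde are taken as catalogue compounds.

## Route

Step 1
Reactants: 1 5-(benzyloxy)benzene-1,3-diol
Product: 3 2-(benzyloxy)-4,6-dihydroxybenzaldehyde, via aryl iminium salt 2 (not isolated)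
Conditions: POCl3, DMF, MeCN, 0 °C to rt; then H2O, 50 °C
Reagents that add atoms: N,N-dimethylformamide CN(C)C=O; water O
Why: Vilsmeier–Haack formylation, in which the chloroiminium ion attacks para to one hydroxyl at the carbon flanked by the other hydroxyl and the benzyloxy group (the preference that gives orcylaldehyde from orcinol and 2,4-dihydroxy-6-methoxybenzaldehyde from 5-methoxyresorcinol), water then hydrolyses iminium salt 2 to the aldehyde, and the minor 2,6-dihydroxy isomer is removed by crystallisation.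

Step 2
Reactants: 3 2-(benzyloxy)-4,6-dihydroxybenzaldehyde; 4 3,4,5-tris(benzyloxy)benzoic acid
Product: 5 3-(benzyloxy)-4-formyl-5-hydroxyphenyl 3,4,5-tris(benzyloxy)benzoate
Conditions: DIC, DMAP (cat.), CH2Cl2/THF, 0 °C to rt
Reagents that add atoms: none
Why: Steglich esterification with one equivalent of acid acylates only the free, more acidic 4-OH (para to CHO), because the 6-OH is locked in a hydrogen bond to the formyl group, as in the 4-O-selective chemistry of 2,4-dihydroxybenzaldehydes.

Step 3
Reactants: 6 3,4,5-tris(benzyloxy)benzaldehyde; 7 nitromethane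
Product: 8 (E)-1,2,3-tris(benzyloxy)-5-(2-nitrovinyl)benzene
Conditions: NH4OAc, AcOH, 100 °C
Reagents that add atoms: none
Why: Henry (nitroaldol) condensation with in situ dehydration gives the conjugated E-nitroalkene as the thermodynamic isomer.

Step 4
Reactants: 5 3-(benzyloxy)-4-formyl-5-hydroxyphenyl 3,4,5-tris(benzyloxy)benzoate; 8 (E)-1,2,3-tris(benzyloxy)-5-(2-nitrovinyl)benzene
Product: 10 rac-5-(benzyloxy)-3-oxo-2-[3,4,5-tris(benzyloxy)phenyl]chroman-7-yl 3,4,5-tris(benzyloxy)benzoate, via nitrochromene 9 (not isolated)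
Conditions: DABCO (0.5 equiv), 4 Å MS, MeCN, 50 °C; then Fe, AcOH/H2O, 80 °C, N2
Reagents that add atoms: water O
Why: Oxa-Michael/intramolecular Henry/dehydration cascade followed in the same flask by an iron-mediated reductive Nef reaction, in which the phenoxide of 5 adds to the β-carbon of 8 (O1–C2), the resulting nitronate, a masked acyl anion at C3, attacks the aldehyde carbon (C3–C4), loss of water gives nitrochromene 9, and Fe/AcOH reduces the nitroalkene to an enamine/imine that hydrolyses to ketone 10; C2 is formed racemic on purpose because it is set in step 5.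

Step 5
Reactants: 10 rac-5-(benzyloxy)-3-oxo-2-[3,4,5-tris(benzyloxy)phenyl]chroman-7-yl 3,4,5-tris(benzyloxy)benzoate
Product: 11 (2R,3R)-5-(benzyloxy)-3-hydroxy-2-[3,4,5-tris(benzyloxy)phenyl]chroman-7-yl 3,4,5-tris(benzyloxy)benzoate
Conditions: RuCl[(R,R)-TsDPEN](p-cymene) (2 mol%), HCO2H/Et3N (5:2), DMF, 30 °C
Reagents that add atoms: none
Why: Proposed new method: Noyori–Ikariya asymmetric transfer hydrogenation run as a dynamic kinetic resolution, in which C2–H of 10 (α to the ketone, benzylic and α-aryloxy) lets the two ketone enantiomers interconvert through the enol in HCO2H/Et3N while the chiral Ru–H reduces only the (2R)-ketone, delivering hydride to the Si face of C3 anti to the C2 aryl group so that 2R and 3R (cis) are set together; the closest known reaction type is the ATH–DKR of α-aryloxy and α-aryl cyclic ketones to cis-alcohols, and the catalyst hand is assigned from the usual quadrant model with the C2 arm in the aryl site, to be confirmed on the first run (the (S,S) complex is used if the sense is opposite).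

Step 6
Reactants: 11 (2R,3R)-5-(benzyloxy)-3-hydroxy-2-[3,4,5-tris(benzyloxy)phenyl]chroman-7-yl 3,4,5-tris(benzyloxy)benzoate
Product: 12 epigallocatechin 7-O-gallate, (2R,3R)-3,5-dihydroxy-2-(3,4,5-trihydroxyphenyl)chroman-7-yl 3,4,5-trihydroxybenzoate
Conditions: H2 (1 atm), Pd(OH)2/C, THF/MeOH, rt
Reagents that add atoms: none
Why: Heterogeneous catalytic hydrogenolysis cleaves all seven O-benzyl groups under neutral conditions that leave the aryl gallate ester, the C2–O1 bond and both stereocentres untouched, as in the debenzylation of benzyl-protected catechin gallates.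

## Compound list

1 | 5-(benzyloxy)benzene-1,3-diol | Oc1cc(O)cc(OCc2ccccc2)c1 | starting material
2 | N-[2-(benzyloxy)-4,6-dihydroxybenzylidene]-N-methylmethanaminium dichlorophosphate (aryl iminium salt) | C[N+](C)=Cc1c(O)cc(O)cc1OCc1ccccc1.[O-]P(=O)(Cl)Cl | intermediate
3 | 2-(benzyloxy)-4,6-dihydroxybenzaldehyde | O=Cc1c(O)cc(O)cc1OCc1ccccc1 | intermediate
4 | 3,4,5-tris(benzyloxy)benzoic acid | O=C(O)c1cc(OCc2ccccc2)c(OCc2ccccc2)c(OCc2ccccc2)c1 | starting material
5 | 3-(benzyloxy)-4-formyl-5-hydroxyphenyl 3,4,5-tris(benzyloxy)benzoate | O=Cc1c(O)cc(OC(=O)c2cc(OCc3ccccc3)c(OCc3ccccc3)c(OCc3ccccc3)c2)cc1OCc1ccccc1 | intermediate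
6 | 3,4,5-tris(benzyloxy)benzaldehyde | O=Cc1cc(OCc2ccccc2)c(OCc2ccccc2)c(OCc2ccccc2)c1 | starting material
7 | nitromethane | C[N+](=O)[O-] | starting material
8 | (E)-1,2,3-tris(benzyloxy)-5-(2-nitrovinyl)benzene | O=[N+]([O-])/C=C/c1cc(OCc2ccccc2)c(OCc2ccccc2)c(OCc2ccccc2)c1 | intermediate
9 | rac-5-(benzyloxy)-3-nitro-2-[3,4,5-tris(benzyloxy)phenyl]-2H-chromen-7-yl 3,4,5-tris(benzyloxy)benzoate (nitrochromene) | O=C(Oc1cc(OCc2ccccc2)c2C=C([N+](=O)[O-])C(c3cc(OCc4ccccc4)c(OCc4ccccc4)c(OCc4ccccc4)c3)Oc2c1)c1cc(OCc2ccccc2)c(OCc2ccccc2)c(OCc2ccccc2)c1 | intermediate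
10 | rac-5-(benzyloxy)-3-oxo-2-[3,4,5-tris(benzyloxy)phenyl]chroman-7-yl 3,4,5-tris(benzyloxy)benzoate | O=C(Oc1cc(OCc2ccccc2)c2CC(=O)C(c3cc(OCc4ccccc4)c(OCc4ccccc4)c(OCc4ccccc4)c3)Oc2c1)c1cc(OCc2ccccc2)c(OCc2ccccc2)c(OCc2ccccc2)c1 | intermediate
11 | (2R,3R)-5-(benzyloxy)-3-hydroxy-2-[3,4,5-tris(benzyloxy)phenyl]chroman-7-yl 3,4,5-tris(benzyloxy)benzoate (2,3-cis) | O=C(Oc1cc(OCc2ccccc2)c2c(c1)O[C@H](c1cc(OCc3ccccc3)c(OCc3ccccc3)c(OCc3ccccc3)c1)[C@H](O)C2)c1cc(OCc2ccccc2)c(OCc2ccccc2)c(OCc2ccccc2)c1 | intermediate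
12 | epigallocatechin 7-O-gallate, (2R,3R)-3,5-dihydroxy-2-(3,4,5-trihydroxyphenyl)chroman-7-yl 3,4,5-trihydroxybenzoate | O=C(Oc1cc(O)c2c(c1)O[C@H](c1cc(O)c(O)c(O)c1)[C@H](O)C2)c1cc(O)c(O)c(O)c1 | target

## Step count and risks

Total step count: 6 (step 4 is a two-stage one-pot operation). Longest linear sequence: 5 (steps 1, 2, 4, 5, 6); step 3 is a one-step branch.

Steps most likely to fail, in order:

Step 4. The nitrostyrene is electron-rich and the aldehyde is hindered, so the cascade may be slow. The aryl gallate of 5 sits on a good phenoxide leaving group and may be transferred or cleaved under DABCO. The crude nitrochromene goes into the iron reduction unpurified. The fallback sets out from 3 (with 8) and comes back at 10, and it annulates before acylating and separates the two stages. Compounds 3 and 8 under the same DABCO conditions give rac-5-(benzyloxy)-3-nitro-2-[3,4,5-tris(benzyloxy)phenyl]-2H-chromen-7-ol F1; only the chelated ortho-OH can close the ring and no activated ester is present. The single free phenol of F1 is then esterified with 4 (DIC, DMAP) to give 9, now isolated and purified. Compound 9 is reduced in a separate operation with Fe/AcOH/H2O to 10.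

Step 5. The ketone carries no aryl group directly on the carbonyl, so the enantioface discrimination and the sense of induction are unproven for this ring system. The fallback sets out from 10 and comes back at 11, and it replaces catalyst control by substrate control plus resolution. L-Selectride (THF, −78 °C) reduces 10 anti to the C2 aryl group, which is the known cis-selective reduction of flavan-3-ones, and gives rac-(2R*,3R*)-5-(benzyloxy)-3-hydroxy-2-[3,4,5-tris(benzyloxy)phenyl]chroman-7-yl 3,4,5-tris(benzyloxy)benzoate F2. Preparative chiral SFC separates 11 from (2S,3S)-5-(benzyloxy)-3-hydroxy-2-[3,4,5-tris(benzyloxy)phenyl]chroman-7-yl 3,4,5-tris(benzyloxy)benzoate F3. F3 is oxidised back to 10 with Dess–Martin periodinane and recycled.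

Step 6. Seven benzyl ethers must be removed from a molecule that also holds an aryl ester and a benzylic C2–O1 bond, and the product is an air-sensitive pyrogallol. The fallback sets out from 11 and comes back at 12, and it replaces reduction by Lewis-acid dealkylation. BCl3 with pentamethylbenzene in CH2Cl2 at −78 °C, followed by a methanol quench, removes the benzyl groups as cations that the pentamethylbenzene traps, with no hydrogen and no palladium. New compounds on the way: none F0.

## Further compounds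

F1 | step 4 | rac-5-(benzyloxy)-3-nitro-2-[3,4,5-tris(benzyloxy)phenyl]-2H-chromen-7-ol | Oc1cc(OCc2ccccc2)c2C=C([N+](=O)[O-])C(c3cc(OCc4ccccc4)c(OCc4ccccc4)c(OCc4ccccc4)c3)Oc2c1
F2 | step 5 | rac-(2R*,3R*)-5-(benzyloxy)-3-hydroxy-2-[3,4,5-tris(benzyloxy)phenyl]chroman-7-yl 3,4,5-tris(benzyloxy)benzoate (1:1 mixture of 11 and F3) | O=C(Oc1cc(OCc2ccccc2)c2c(c1)O[C@H](c1cc(OCc3ccccc3)c(OCc3ccccc3)c(OCc3ccccc3)c1)[C@H](O)C2)c1cc(OCc2ccccc2)c(OCc2ccccc2)c(OCc2ccccc2)c1.O=C(Oc1cc(OCc2ccccc2)c2c(c1)O[C@@H](c1cc(OCc3ccccc3)c(OCc3ccccc3)c(OCc3ccccc3)c1)[C@@H](O)C2)c1cc(OCc2ccccc2)c(OCc2ccccc2)c(OCc2ccccc2)c1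
F3 | step 5 | (2S,3S)-5-(benzyloxy)-3-hydroxy-2-[3,4,5-tris(benzyloxy)phenyl]chroman-7-yl 3,4,5-tris(benzyloxy)benzoate | O=C(Oc1cc(OCc2ccccc2)c2c(c1)O[C@@H](c1cc(OCc3ccccc3)c(OCc3ccccc3)c(OCc3ccccc3)c1)[C@@H](O)C2)c1cc(OCc2ccccc2)c(OCc2ccccc2)c(OCc2ccccc2)c1
F0 | step 6 | none | none
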